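A small charge of substrate, dripped into waiting activator in flask delta, makes ring over the whole feed, and the end share depends on how much of that ring is still there.

| setting | blue | violet | green | ochre | epsilon | gamma | alpha | delta |
|---|---|---|---|---|---|---|---|---|
| substrate | 20 mM | 20 mM | 20 mM | 40 mM | 20 mM | 20 mM | 20 mM | 20 mM (fed, over 12 h) |
| activator | 1.5 equiv | 2.1 equiv | 3.3 equiv | 1.5 equiv | 1.50 equiv (fed, over 12 h) | 1.50 equiv | 1.50 equiv (in portions, 3, over 12 h) | 1.50 equiv |
| remark | run made earlier | run made earlier | run made earlier | run made earlier | all else is in the flask from the start; the feed brings no volume worth counting | everything together at the start | first portion at the start, last at 12 h | all else is in the flask from the start; the feed brings no volume worth counting |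
| time |  |  |  |  | 2.5 d | 2.5 d | 2.5 d | 2.5 d |

| run | time / h | ring / % | open dimer / % |
|---|---|---|---|
| blue | 8.00 | 50.8 | 37.6 |
| blue | 15.0 | 43.1 | 37.8 |
| blue | 20.0 | 38.8 | 39.6 |
| blue | 30.0 | 30.4 | 39.2 |
| blue | 40.0 | 23.2 | 40.0 |
| violet | 3.00 | 51.5 | 28.6 |
| violet | 5.00 | 57.1 | 29.6 |
| violet | 10.0 | 57.0 | 28.7 |
| violet | 20.0 | 44.6 | 29.5 |
| violet | 40.0 | 26.4 | 31.8 |
| green | 3.00 | 57.0 | 19.6 |
| green | 5.00 | 67.0 | 21.4 |
| green | 10.0 | 64.4 | 21.4 |
| green | 20.0 | 51.1 | 21.1 |
| green | 40.0 | 30.5 | 19.7 |
| ochre | 8.00 | 48.8 | 39.3 |
| ochre | 15.0 | 42.5 | 41.2 |
| ochre | 20.0 | 38.7 | 40.5 |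
| ochre | 30.0 | 27.7 | 40.9 |
| ochre | 40.0 | 23.2 | 42.5 |

(each reading ± 1 percentage point)

- percent here means substrate units held: one open dimer counts as two
- steps under discussion: substrate + activator -> activated form; activated form -> ring; substrate + activated form -> open dimer; ring -> over-reaction product; substrate -> decomposition product

1. the flask that comes out highest in share of ring in ring plus open dimer, or "all alike" when all lie within 1.5 percentage points (epsilon / gamma / alpha / delta / all alike)
2. share of ring in ring plus open dimer at the end, epsilon
3. share of ring in ring plus open dimer at the end, gamma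
4. share of ring in ring plus open dimer at the end, alpha
5. share of ring in ring plus open dimer at the end, delta

From blue, ring decays at 0.0248 h⁻¹. From violet, the ring still to come shrinks at a closing rate of 0.475 h⁻¹. Dimer times equivalents reads 0.603 in violet and 0.600 in blue but 0.696 in green, so it is no constant, and we use the violet value as a rough stand-in for the ratio of capture to activation.

We carry the survival factor, the part of the ring made that still stands at the end. Ring made at the start would keep 22.6%, and ring made at the end of the feed 30.4%. Delta makes ring steadily through its feed, so it lies between them, and we freeze its ring at mid-feed: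

survival factor = exp(−decay rate × (time − half the feed)) = 26.2%

For the dimer, instant closing would leave none in delta, and a feed of no length is blue's recipe, which read 40.0% at 40.0 h. Closing takes 2.11 h, shorter than the feed, so [activated form] freezes at feed rate over closing rate. With activator at a mean of 1.00 equiv, and each capture counting two units:

dimer = 21.1%, share = 49.5%

Gamma, blue's recipe, makes its ring early, so with the start-made factor and blue's dimer we get 25.3%. We give epsilon and alpha no number, and we name delta.

The forecast also names delta, with 17.5%, 27.3%, 20.5% and 45% for epsilon, gamma, alpha and delta, on the ground that the substrate feed “keeps substrate starved”; its delta lies below our 49.5%.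

The flasks give 11.7%, 26.4%, 11.7% and 55.4% in that order, and delta comes highest.

    substrate + activator → activated form (k = 1.98 M⁻¹ min⁻¹)
    activated form → ring (k = 0.00819 min⁻¹)
    substrate + activated form → open dimer (k = 1.60 M⁻¹ min⁻¹)
    ring → over-reaction product (k = 4.24 × 10⁻⁴ min⁻¹)
    substrate → decomposition product (k = 4.59 × 10⁻⁶ min⁻¹)

In delta, activation, closing and capture ran together through the feed, ending with substrate at 4.58%, activated form at 12.4% and dimer at 16.6%. Afterwards ring decay ran with dimer at 17.8%, taking ring from 58.3% to 22.1%, so delta kept 26.9% of its ring made against our 26.2%. In epsilon, half the ring-making was done by 0.251 d, which gives the same 26.2%, and epsilon kept 25.5%.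

(All runs come from a simulation with made-up constants; noise was put on by code.)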